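The ratio of the constant that makes target to the constant with which starting material destroys it, 0.395 M, is the concentration at which target would stand still, and it lies above the charge.

starting material 0.30 M; time 20 min

    starting material → target (k1 = 0.015 s⁻¹)
    other conformer → isomer of the product (k2 = 0.014 s⁻¹)
    starting material ⇌ other conformer (K3 = 0.80, k3 = 0.0088 s⁻¹)
    starting material + target → side product (k4 = 0.038 M⁻¹ s⁻¹)

- in percentages every species weighs as the starting material in it: one side product counts as two
- in a conversion other conformer counts as not yet reacted
- the reaction counts as stopped when no species that holds the starting material changes by six tenths of a point or more over the second half of the time
- run time (flask): 20 min

* at 20 min, what has stopped the reaction, if anything has (other conformer counts as not reacted) (forward and back rates have come level / all of the starting material has reacted / it is still moving)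
* part of the starting material that has turned into other species by 20 min (other conformer does not count)
* target at 20 min, in percent of the starting material charged
* side product at 20 min, in percent of the starting material charged

Both rates carry c(starting material), so I clock target not by time but by the exposure X, the area under c(starting material) against time:

c(target) = 0.395 M × (1 − exp(−0.038 M⁻¹ s⁻¹ × X))

The exits have half-lives of 0.770 min and 0.825 min, far shorter than the run, so I reckon the run as finished. Other conformer returns part of what it receives, which leaves a net leak to isomer of 0.00493 s⁻¹ per unit of c(starting material). Each target destroyed takes one more starting material with it, so the charge balances through the drain, the starting material lost per unit of exposure when target is counted back, 0.0349 s⁻¹: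

0.30 M + c(target) = 0.0349 s⁻¹ × X

Target found cannot be negative, nor exceed what was made, so X lies between 8.59 M·s and 15.1 M·s. Passing each bound through both lines tightens the bracket on target:

first pass: 0.110 M to 0.172 M
next pass: 0.142 M to 0.159 M
last pass: 50.2% to 51.7% of the charge

The forecast reads all of the starting material has reacted, conversion 100%, target 51.3% and side product 27.4%, holding that “20 min is far more than enough to consume everything”, and its target lies inside my bracket .

The simulation gives all of the starting material has reacted, with 0% left, conversion 100%, target 51.3% and side product 27.4%.

Striking out the turning of starting material + target into side product lifts target in this flask from 51.3% to 75.3%, at most the largest single effect . The drain turns this flask's target into an exposure of 13.0 M·s, and what was made minus what remains, doubled, gives 27.4% side product. In the neighbour charged with 0.75 M, its target of 35.2% gives an exposure of 29.0 M·s, hence 45.8% side product, where that flask holds 45.8%.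

All constants were chosen freely; the rest is arithmetic.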